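In this flask X cannot exceed what has left the solid, so I began with the dissolved pool, X plus D, and not with the enzyme.

| flask | Z | L | remark | time |
|---|---|---|---|---|
| midnight | 0.20 M | 1.7 µM | the very flask that is asked about, followed so far |  |
| winter | 0.20 M | 0.85 µM | run made earlier |  |
| flask | 0.20 M | 1.7 µM |  | 6.0 h |

- midnight (time / min: X / %, D / %): 2.50: 0.9, 0.5; 4.00: 0.5, 0.3; 6.00: 0.2, 1.8; 10.0: 0.2, 2.0; 20.0: 3.4, 3.1; 30.0: 3.7, 3.0
- winter (time / h: X / %, D / %): 0.167: 0, 3.7; 0.500: 2.4, 3.7; 0.833: 6.8, 5.9; 1.33: 9.2, 9.7; 2.00: 14.3, 12.0; 2.50: 17.9, 13.9

(scatter of a reading: 1 percentage point)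

- how much X there is at 6.0 h, in percent of the Z charged
- concentration of D in solution at 3.0 h, in percent of saturation
- the change that raises the amount of X at 6.0 h, in percent of the Z charged most ("none" if none brings more than 2 percentage points) (red / ochre / blue / none)
- amount of X at 6.0 h, in percent of the Z charged, after ochre

- red: doubling the dissolution coefficient of Z, all else as stated
- ochre: doubling the amount of L, all else as stated
- blue: doubling the solubility of Z, all else as stated

- Z is a solid; its amount is given per volume of the solution
- the earlier runs were read with a standard deviation of 1 percentage point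
- at the start none of Z is in solution
- D is what Z becomes in solution
- D means what is dissolved; the solid is not counted in it

The midnight pool at 30.0 min was 6.70%. The winter pool at 0.500 h was 6.10%, with half the L. So the pool did not follow L in these readings. It rose by 0.134 /h of the charge, which gave 80.4% by 6.0 h.

But that pool was not X. I read the split, X over D at the last winter reading, as 1.29. One pair is a weak ground. Yet the last midnight pair gave 1.23, close to the split at a different L. That looked like thermodynamic rather than kinetic control, so I expected ochre to leave X where it stood.

The straight line had its own flaw. Late in the winter run the pool rose by 0.110 /h, slower than the midnight pool had risen. I let the rise fall in proportion to D, which gave a brake of 0.231 /h and a ceiling for D near 59.6%. On that reckoning the pool relaxed at 0.101 /h. That gave X of 34.9% at 6.0 h, and D at 26.1% of the ceiling at 3.0 h. Two noisy rates carried this, and my readings ended at 2.50 h. I left red against blue open.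

The forecast, unlike my reckoning, stood at 77%, 8%, blue and 84%, on the ground: “dissolution and Vmax nearly balance”.

The flask gave 30.1%, 30.1%, red with a gain of 4.6 percentage points, and 30.3% after ochre.

    D + L ⇌ J (K = 13.0 /M, k = 13000 /M/s)
    J ⇌ L + X (K = 0.100 M, k = 9900 /min)
    Z ⇌ D, rate k3*(cs3 - [D]) while solid is left; crystals form when [D] > cs3 (solubility = 0.110 M, k = 0.00500 /min)
    2 D → E (k = 0.0480 /M/min)

At 6.00 h the asked flask also held E at 18.5%. The split applied to its D of 23.4% makes 30.2% of X, against 30.1%. In the neighbour charged with 0.80 M of Z, D stood at 5.86% of its own charge at 6.00 h. The split makes that 7.56% of X, and the neighbour held 7.53%.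

Readings and results come from a simulation for substances that don't exist.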